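**Retrosynthetic overview**
1. Target 15 ⇐ 12 (sulfate the only free phenol, then deacetylate) ⇐ pentaacetate 11 ⇐ pentamethyl ether 9; O7 is singled out by selective 7-deacetylation.
2. Ring C of 9 ⇐ 2-hydroxyaryl ynone 8 (6-endo oxa-Michael), with the phenol freed from 7 by chelation-controlled demethylation.
3. Key C4–C3 bond of ynone 7 ⇐ aldehyde 3 used as an acyl anion (carbene-derived Breslow intermediate 6) + alkynyl(phenyl)iodonium salt 5.
4. 3 ⇐ 1 (Vilsmeier formylation); 5 ⇐ 4 + PhI(OH)OTs. Rings A and B are bought; ring C is the only ring formed.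

Assumption: the target has no stereocentre, so it is made as the single achiral compound drawn, in the free hydrogen sulfate form (the salt from the last step is converted by cold cation exchange).

**Step 1**
Reactants: 1 1,2,3,5-tetramethoxybenzene
Product: 3 2,3,4,6-tetramethoxybenzaldehyde, via aryl iminium salt 2 (not isolated)
Conditions: POCl3 (1.2 equiv), DMF, 0 → 60 °C; then H2O, 60 °C
Reagents that add atoms: N,N-dimethylformamide CN(C)C=O (formyl carbon); water O (carbonyl oxygen)
Why: Vilsmeier–Haack formylation, in which the two free ring positions of 1 are equivalent and strongly activated, so hydrolysis of iminium salt 2 gives a single aldehyde.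

**Step 2**
Reactants: 4 4-ethynyl-1,2-dimethoxybenzene
Product: 5 [(3,4-dimethoxyphenyl)ethynyl](phenyl)iodonium 4-methylbenzenesulfonate
Conditions: PhI(OH)OTs (1.05 equiv), 4 Å MS, CH2Cl2, rt, dark; Et2O precipitation, store cold
Reagents that add atoms: [hydroxy(tosyloxy)iodo]benzene Cc1ccc(S(=O)(=O)OI(O)c2ccccc2)cc1
Why: Koser-type ligand exchange of a terminal arylalkyne at trivalent iodine with loss of water gives the alkynyl(aryl)iodonium tosylate, which makes the former acetylide carbon an electrophile.

**Step 3**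
Reactants: 3 2,3,4,6-tetramethoxybenzaldehyde; 5 [(3,4-dimethoxyphenyl)ethynyl](phenyl)iodonium 4-methylbenzenesulfonate
Product: 7 3-(3,4-dimethoxyphenyl)-1-(2,3,4,6-tetramethoxyphenyl)prop-2-yn-1-one, via Breslow enaminol 6 (not isolated)
Conditions: 2-(pentafluorophenyl)-6,7-dihydro-5H-pyrrolo[2,1-c][1,2,4]triazol-2-ium tetrafluoroborate (20 mol%), iPr2NEt (1.5 equiv), toluene/CH2Cl2, −40 → 0 °C
Reagents that add atoms: none
Why: N-heterocyclic-carbene-catalysed C–H alkynylation of an aldehyde, in which the carbene turns the formyl carbon into a nucleophilic acyl anion equivalent (6) that displaces iodobenzene at the alkynyl carbon and then releases the carbene, the di-ortho-substituted aldehyde being unable to self-condense and a small electron-poor N-aryl carbene being chosen to reach the hindered formyl group.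

**Step 4**
Reactants: 7 3-(3,4-dimethoxyphenyl)-1-(2,3,4,6-tetramethoxyphenyl)prop-2-yn-1-one
Product: 9 2-(3,4-dimethoxyphenyl)-5,7,8-trimethoxy-4H-chromen-4-one (hypolaetin pentamethyl ether), via 2-hydroxyaryl ynone 8 (not isolated)
Conditions: BCl3 (1.2 equiv), CH2Cl2, −78 → 0 °C; MeOH, evaporate; then DMAP (0.3 equiv), Et3N (2 equiv), DMF, 40 °C
Reagents that add atoms: none
Why: Chelation-controlled Lewis-acid demethylation, in which ketone-bound BCl3 cleaves only an ortho methoxy group and of the two the one buttressed by the neighbouring 3-methoxy group (as in the classical preparation of 2-hydroxy-3,4,6-trimethoxyphenyl ketones), followed by DMAP-catalysed 6-endo-dig oxa-Michael cyclisation that closes ring C as the flavone and not the aurone.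

**Step 5**
Reactants: 9 2-(3,4-dimethoxyphenyl)-5,7,8-trimethoxy-4H-chromen-4-one
Product: 11 2-(3,4-diacetoxyphenyl)-5,7,8-triacetoxy-4H-chromen-4-one (hypolaetin pentaacetate), via hypolaetin 10 (not isolated)
Conditions: BBr3 (10 equiv), CH2Cl2, −78 °C → rt, Ar; MeOH at −20 °C, evaporate; then Ac2O, pyridine, DMAP (cat.), rt, Ar
Reagents that add atoms: acetic anhydride CC(=O)OC(C)=O
Why: Exhaustive BBr3 ether cleavage under anhydrous conditions that avoid the protic-acid ring opening and reclosure (Wessely–Moser rearrangement) of 5,7,8-trioxygenated flavones, followed at once by peracetylation to protect the air-sensitive pentaphenol.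

**Step 6**
Reactants: 11 2-(3,4-diacetoxyphenyl)-5,7,8-triacetoxy-4H-chromen-4-one
Product: 12 2-(3,4-diacetoxyphenyl)-5,8-diacetoxy-7-hydroxy-4H-chromen-4-one
Conditions: PhSH (1.5 equiv), imidazole (0.5 equiv), NMP, 0 °C → rt
Reagents that add atoms: none
Why: Chemoselective thiolysis of the most electrophilic aryl ester, the 7-acetate having the best leaving group (the 7-phenoxide is a vinylogous carboxylate of the C4 carbonyl), so that it alone is removed and an 8-to-7 acetyl shift is thermodynamically disfavoured for the same reason.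

**Step 7**
Reactants: 12 2-(3,4-diacetoxyphenyl)-5,8-diacetoxy-7-hydroxy-4H-chromen-4-one
Product: 15 8-hydroxyluteolin 7-sulfate (2-(3,4-dihydroxyphenyl)-5,8-dihydroxy-4-oxo-4H-chromen-7-yl hydrogen sulfate), via pyridinium sulfate salt 13 (not isolated), via ammonium salt 14 (not isolated)
Conditions: SO3·pyridine (4 equiv), pyridine, rt; MeOH quench, evaporate; NH3 (7 M in MeOH), 0 °C, Ar; evaporate; sulfonic acid resin (H+ form), H2O, 0 °C; lyophilise at once
Reagents that add atoms: sulfur trioxide–pyridine complex [O-]S(=O)(=O)[n+]1ccccc1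
Why: O-sulfation of the single free phenol with the SO3·pyridine complex, then ammonolysis of the four aryl acetates (to which the aryl sulfate monoanion is inert) and cation exchange to the free hydrogen sulfate.

**Compound list**
1 | 1,2,3,5-tetramethoxybenzene | COc1cc(OC)c(OC)c(OC)c1 | starting material
2 | N,N-dimethyl(2,3,4,6-tetramethoxyphenyl)methaniminium dichlorophosphate | COc1cc(OC)c(C=[N+](C)C)c(OC)c1OC.[O-]P(=O)(Cl)Cl | intermediate
3 | 2,3,4,6-tetramethoxybenzaldehyde | COc1cc(OC)c(C=O)c(OC)c1OC | intermediate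
4 | 4-ethynyl-1,2-dimethoxybenzene | C#Cc1ccc(OC)c(OC)c1 | starting material
5 | [(3,4-dimethoxyphenyl)ethynyl](phenyl)iodonium 4-methylbenzenesulfonate | COc1ccc(C#C[I+]c2ccccc2)cc1OC.Cc1ccc(S(=O)(=O)[O-])cc1 | intermediate
6 | Breslow enaminol from 3 and the triazolylidene: 3-[hydroxy(2,3,4,6-tetramethoxyphenyl)methylidene]-2-(pentafluorophenyl)-2,5,6,7-tetrahydro-3H-pyrrolo[2,1-c][1,2,4]triazole (enol geometry not defined) | COc1cc(OC)c(C(O)=C2N(c3c(F)c(F)c(F)c(F)c3F)N=C3CCCN23)c(OC)c1OC | intermediate
7 | 3-(3,4-dimethoxyphenyl)-1-(2,3,4,6-tetramethoxyphenyl)prop-2-yn-1-one | COc1cc(OC)c(C(=O)C#Cc2ccc(OC)c(OC)c2)c(OC)c1OC | intermediate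
8 | 3-(3,4-dimethoxyphenyl)-1-(2-hydroxy-3,4,6-trimethoxyphenyl)prop-2-yn-1-one | COc1cc(OC)c(C(=O)C#Cc2ccc(OC)c(OC)c2)c(O)c1OC | intermediate
9 | 2-(3,4-dimethoxyphenyl)-5,7,8-trimethoxy-4H-chromen-4-one | COc1ccc(-c2cc(=O)c3c(OC)cc(OC)c(OC)c3o2)cc1OC | intermediate
10 | hypolaetin, 2-(3,4-dihydroxyphenyl)-5,7,8-trihydroxy-4H-chromen-4-one | O=c1cc(-c2ccc(O)c(O)c2)oc2c(O)c(O)cc(O)c12 | intermediate
11 | hypolaetin pentaacetate | CC(=O)Oc1ccc(-c2cc(=O)c3c(OC(C)=O)cc(OC(C)=O)c(OC(C)=O)c3o2)cc1OC(C)=O | intermediate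
12 | 2-(3,4-diacetoxyphenyl)-5,8-diacetoxy-7-hydroxy-4H-chromen-4-one | CC(=O)Oc1ccc(-c2cc(=O)c3c(OC(C)=O)cc(O)c(OC(C)=O)c3o2)cc1OC(C)=O | intermediate
13 | pyridinium 2-(3,4-diacetoxyphenyl)-5,8-diacetoxy-4-oxo-4H-chromen-7-yl sulfate | CC(=O)Oc1ccc(-c2cc(=O)c3c(OC(C)=O)cc(OS(=O)(=O)[O-])c(OC(C)=O)c3o2)cc1OC(C)=O.c1cc[nH+]cc1 | intermediate
14 | ammonium 2-(3,4-dihydroxyphenyl)-5,8-dihydroxy-4-oxo-4H-chromen-7-yl sulfate | O=c1cc(-c2ccc(O)c(O)c2)oc2c(O)c(OS(=O)(=O)[O-])cc(O)c12.[NH4+] | intermediate
15 | 8-hydroxyluteolin 7-sulfate | O=c1cc(-c2ccc(O)c(O)c2)oc2c(O)c(OS(=O)(=O)O)cc(O)c12 | target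

**Totals**
Total steps: 7. Longest linear sequence: 6 (steps 1, 3, 4, 5, 6, 7; equally 2, 3, 4, 5, 6, 7).

**Three steps most likely to fail**

Step 3. The di-ortho-methoxy, electron-rich aldehyde 3 may be too hindered to form the Breslow intermediate, or the electron-rich iodonium salt 5 may decompose under the amine base. The fallback sets out from 3 and 4 and gives up the catalytic acyl anion for conventional polarity. Alkyne 4 is deprotonated with n-BuLi (THF, −78 °C) and added to 3 to give racemic 3-(3,4-dimethoxyphenyl)-1-(2,3,4,6-tetramethoxyphenyl)prop-2-yn-1-ol F1. Oxidation of F1 with MnO2 (CH2Cl2, rt) removes the transient stereocentre and comes back to the route at 7.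

Step 4. The free ynone may not survive BCl3 (chloride or HCl addition), and 5-exo closure to the aurone could compete. The fallback sets out from 7 and masks the alkyne first. Et2NH (EtOH, rt) adds to the ynone to give (E)-3-(diethylamino)-3-(3,4-dimethoxyphenyl)-1-(2,3,4,6-tetramethoxyphenyl)prop-2-en-1-one F2. BCl3 (CH2Cl2, −78 → 0 °C) then cleaves the same buttressed ortho methoxy group to give (E)-3-(diethylamino)-3-(3,4-dimethoxyphenyl)-1-(2-hydroxy-3,4,6-trimethoxyphenyl)prop-2-en-1-one F3. Warming F3 with dilute aqueous HCl in EtOH closes ring C by intramolecular addition–elimination with loss of diethylamine; only the six-membered ring can form, and the route is rejoined at 9.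

Step 6. The 8-acetate next to the 7-position may migrate or be lost as well, giving mixtures. Loss of the 5-acetate would be harmless, since the chelated 5-OH does not sulfate. The fallback sets out from 10, isolated under argon after the BBr3 stage of step 5 instead of being acetylated, and makes no new compound (F0). It sulfates 10 directly under acidity control with tetrabutylammonium hydrogen sulfate and N,N'-dicyclohexylcarbodiimide in pyridine at 4 °C, conditions under which the most acidic 7-OH of flavones reacts first. The monosulfate is separated from minor regioisomers by reversed-phase chromatography and passed through the H+ resin, coming back at 15.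

**Further compounds**
F1 | step 3 | racemic 3-(3,4-dimethoxyphenyl)-1-(2,3,4,6-tetramethoxyphenyl)prop-2-yn-1-ol | COc1cc(OC)c(C(O)C#Cc2ccc(OC)c(OC)c2)c(OC)c1OC
F2 | step 4 | (E)-3-(diethylamino)-3-(3,4-dimethoxyphenyl)-1-(2,3,4,6-tetramethoxyphenyl)prop-2-en-1-one | CCN(CC)/C(c1ccc(OC)c(OC)c1)=C/C(=O)c1c(OC)cc(OC)c(OC)c1OC
F3 | step 4 | (E)-3-(diethylamino)-3-(3,4-dimethoxyphenyl)-1-(2-hydroxy-3,4,6-trimethoxyphenyl)prop-2-en-1-one | CCN(CC)/C(c1ccc(OC)c(OC)c1)=C/C(=O)c1c(OC)cc(OC)c(OC)c1O
F0 | step 6 | none | none
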